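**Plan**

1. Numbering: ring B is the dihydrofuran (O1, C2, C3, C3a, C7a) and ring A the carbocycle (C3a, C4–C7, C7a). Chain carbons carry carotenoid numbers (C9 on C2, C8' = CHO); the target is (3R,5R,8R)-5,8-epoxy-3-hydroxy-5,8-dihydro-8'-apo-β-caroten-8'-al.
2. Retrosynthesis first cuts the polyene at C11=C12 (Wittig) and C11'=C12' (Horner–Wadsworth–Emmons), traces the C8' aldehyde to an ester and the C6 carbinol to a ketone.
3. Ring A then shows a 1,3-dioxygenated unit C5–C6(O)–C7–C7a(O1) and an exocyclic C3=C3a alkene beside the gem-dimethyl C4. These are a 1-alkoxy-3-silyloxy diene and a 1,1-dimethylallene used through its distal π bond, already joined by O1–C2, so C4–C5 and C3a–C7a are cut together by a retro intramolecular Diels–Alder reaction that opens rings A and B at once.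
4. Forward: C5 enal → propargylic alcohol → α-allenic alcohol → dienyl ether → cycloaddition (rings A and B together) → C6 adjustment → phosphonium salt → Wittig with a C15 ester aldehyde → aldehyde.
5. Stereochemistry: C2 from a catalyst-controlled alkynylation; C7a relayed from C2 in the cycloaddition (epimer separable); C6 by hydride attack anti to the axial methyls, then Mitsunobu inversion; (E)-alkenes from stabilised ylide and phosphonate olefinations plus thermal equilibration.

Key step: step 6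

Assumption: 3-methoxy-3-methylbut-1-yne (4), ethyl (2E)-4-bromo-2-methylbut-2-enoate (19) and the C10 dialdehyde (21) are taken as catalogue compounds.

**Route**

Step 1
Reactants: 1 (tert-butyldimethylsilyloxy)acetaldehyde; 2 2-(triphenyl-λ5-phosphanylidene)propanal
Product: 3 (2E)-4-[(tert-butyldimethylsilyl)oxy]-2-methylbut-2-enal
Conditions: toluene, 80 °C
Reagents that add atoms: none
Why: Wittig olefination with a formyl-stabilised ylide is (E)-selective and stops at the α-branched enal, which fixes the later C9=C10 geometry.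

Step 2
Reactants: 3 (2E)-4-[(tert-butyldimethylsilyl)oxy]-2-methylbut-2-enal; 4 3-methoxy-3-methylbut-1-yne
Product: 6 (2E,4S)-1-[(tert-butyldimethylsilyl)oxy]-7-methoxy-3,7-dimethyloct-2-en-5-yn-4-ol, via methylzinc acetylide 5 (not isolated)
Conditions: Me2Zn, (R,R)-ProPhenol (20 mol %), Ph3P=O (40 mol %), toluene, 0 °C
Reagents that add atoms: none
Why: Zinc–ProPhenol catalysed enantioselective alkynylation of an enal, in which the bimetallic catalyst should deliver the acetylide to the Re face and set the carbinol centre (later C2) as 4S; the sense of induction is to be confirmed and the antipodal ligand used if it proves opposite.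

Step 3
Reactants: 6 (2E,4S)-1-[(tert-butyldimethylsilyl)oxy]-7-methoxy-3,7-dimethyloct-2-en-5-yn-4-ol
Product: 7 (2E,4R)-1-[(tert-butyldimethylsilyl)oxy]-3,7-dimethylocta-2,5,6-trien-4-ol
Conditions: LiAlH4, THF, 0 to 40 °C
Reagents that add atoms: none
Why: Hydroxyl-directed trans-hydroalumination puts hydride on the proximal alkyne carbon, and anti-elimination of the tertiary methoxide (formal SN2' hydride substitution) gives the 1,1-dimethylallene without touching the carbinol centre, whose descriptor becomes R by priority change only.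

Step 4
Reactants: 7 (2E,4R)-1-[(tert-butyldimethylsilyl)oxy]-3,7-dimethylocta-2,5,6-trien-4-ol; 8 pent-3-yn-2-one
Product: 9 (3E)-4-({(2E,4R)-1-[(tert-butyldimethylsilyl)oxy]-3,7-dimethylocta-2,5,6-trien-4-yl}oxy)pent-3-en-2-one
Conditions: PMe3 (20 mol %), CH2Cl2, 0 °C to rt
Reagents that add atoms: none
Why: Phosphine-catalysed oxa-Michael addition of the alcohol to the ynone should give the thermodynamically preferred (E)-β-alkoxy enone under neutral conditions that spare the acid-labile doubly allylic carbinol.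

Step 5
Reactants: 9 (3E)-4-({(2E,4R)-1-[(tert-butyldimethylsilyl)oxy]-3,7-dimethylocta-2,5,6-trien-4-yl}oxy)pent-3-en-2-one
Product: 11 tert-butyl{[(2E,4R)-3,7-dimethyl-4-({(2E)-4-[(triethylsilyl)oxy]penta-2,4-dien-2-yl}oxy)octa-2,5,6-trien-1-yl]oxy}dimethylsilane, via lithium dienolate 10 (not isolated)
Conditions: LiN(iPr)2, THF, −78 °C; then Et3SiCl, −78 to 0 °C
Reagents that add atoms: chlorotriethylsilane, CC[Si](Cl)(CC)CC
Why: Kinetic deprotonation of the vinylogous ester at the α'-methyl group (Stork–Danheiser regiochemistry) and O-silylation give the cross-conjugated 1-alkoxy-3-silyloxy diene.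

Step 6
Reactants: 11 tert-butyl{[(2E,4R)-3,7-dimethyl-4-({(2E)-4-[(triethylsilyl)oxy]penta-2,4-dien-2-yl}oxy)octa-2,5,6-trien-1-yl]oxy}dimethylsilane
Product: 12 (2R,7aR)-2-[(2E)-4-{[tert-butyl(dimethyl)silyl]oxy}but-2-en-2-yl]-4,4,7a-trimethyl-6-[(triethylsilyl)oxy]-2,4,5,7a-tetrahydro-1-benzofuran
Conditions: 2,6-di-tert-butylpyridine and BHT (5 mol % each), CH2Cl2 (0.02 M), 12 kbar, 40 °C
Reagents that add atoms: none
Why: Proposed new method: a concerted, asynchronous [4+2] cycloaddition in which the cisoid diene C5=C6–C7=C7a adds across the distal C3a=C4 π bond of the 1,1-dimethylallene, forming C3a–C7a and C4–C5 together while the proximal allene π bond survives as C3=C3a and the diene oxygen as the C6 silyl enol ether; the closest known reaction type is the intramolecular Diels–Alder addition of a diene to the terminal π bond of an allene whose other terminus is linked to the diene by two atoms (arene–allenecarboxamide and furan–allenyl ether cases), not yet shown for an acyclic dienyl ether of an α-allenic alcohol. Ring B (O1–C2–C3=C3a–C7a) closes through the tether as the five-membered ring of a fused, type 1 intramolecular Diels–Alder reaction, and ring A (C3a–C4–C5–C6–C7–C7a) closes as the new cyclohexene. C7a is the only new stereocentre and is controlled by C2: the forming ring B is flat and lies in the mirror plane of the dimethylallene, the two C2 substituents point to its two faces, and the butenyl group should take the face shared with the planar C7–H and avoid the inside methyl on C7a, which places it trans to that methyl as in 2R,7aR; the C7a epimer is a diastereomer and is removed on Et3N-deactivated silica. Site selectivity for the distal π bond follows from the short O1–C2 link, since addition to C3=C3a would require a bridged bicycle, and the (E)-enol ether keeps O1 outside the diene where the link can reach C3a. The periselectivity needed is [4+2] over the [3,3] (Claisen) shift open to this allyl and allenylmethyl vinyl ether; the 3-silyloxy group populates the cisoid diene, strain release at the sp carbon lowers the cycloaddition barrier, and 12 kbar at 40 °C favours the pathway with the more negative activation volume, which is the cycloaddition. The hindered base protects the silyl enol ether from adventitious acid.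

Step 7
Reactants: 12 (2R,7aR)-2-[(2E)-4-{[tert-butyl(dimethyl)silyl]oxy}but-2-en-2-yl]-4,4,7a-trimethyl-6-[(triethylsilyl)oxy]-2,4,5,7a-tetrahydro-1-benzofuran
Product: 13 (2R,7aR)-2-[(2E)-4-{[tert-butyl(dimethyl)silyl]oxy}but-2-en-2-yl]-4,4,7a-trimethyl-2,4,5,7a-tetrahydro-1-benzofuran-6(7H)-one
Conditions: Bu4NF (1.05 equiv), AcOH (1.5 equiv), THF, −40 °C
Reagents that add atoms: none
Why: Buffered fluoride desilylation cleaves the triethylsilyl enol ether much faster than the primary silyl ether and protonates the enolate at once, so the β-alkoxy ketone is not exposed to base that could open ring B by retro-oxa-Michael reaction.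

Step 8
Reactants: 13 (2R,7aR)-2-[(2E)-4-{[tert-butyl(dimethyl)silyl]oxy}but-2-en-2-yl]-4,4,7a-trimethyl-2,4,5,7a-tetrahydro-1-benzofuran-6(7H)-one
Product: 14 (2R,6S,7aR)-2-[(2E)-4-{[tert-butyl(dimethyl)silyl]oxy}but-2-en-2-yl]-4,4,7a-trimethyl-2,4,5,6,7,7a-hexahydro-1-benzofuran-6-ol
Conditions: LiBH(s-Bu)3, THF, −78 °C; then H2O
Reagents that add atoms: none
Why: Substrate-controlled hydride reduction in which the bulky borohydride attacks the ring A carbonyl from the face opposite the axial C7a and C4 methyl groups (equatorial attack), giving the axial 6S alcohol cis to the C7a methyl.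

Step 9
Reactants: 14 (2R,6S,7aR)-2-[(2E)-4-{[tert-butyl(dimethyl)silyl]oxy}but-2-en-2-yl]-4,4,7a-trimethyl-2,4,5,6,7,7a-hexahydro-1-benzofuran-6-ol
Product: 15 (2R,6R,7aR)-2-[(2E)-4-{[tert-butyl(dimethyl)silyl]oxy}but-2-en-2-yl]-4,4,7a-trimethyl-2,4,5,6,7,7a-hexahydro-1-benzofuran-6-yl benzoate
Conditions: PhCO2H, PPh3, diisopropyl azodicarboxylate, toluene, 0 °C to rt
Reagents that add atoms: benzoic acid, O=C(O)c1ccccc1
Why: Mitsunobu esterification displaces the activated axial oxygen by SN2 from the unhindered face, inverting C6 to the required 6R configuration (oxygen cis to O1, trans to the C7a methyl) and leaving it protected as the benzoate.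

Step 10
Reactants: 15 (2R,6R,7aR)-2-[(2E)-4-{[tert-butyl(dimethyl)silyl]oxy}but-2-en-2-yl]-4,4,7a-trimethyl-2,4,5,6,7,7a-hexahydro-1-benzofuran-6-yl benzoate
Product: 16 (2R,6R,7aR)-2-[(2E)-4-hydroxybut-2-en-2-yl]-4,4,7a-trimethyl-2,4,5,6,7,7a-hexahydro-1-benzofuran-6-yl benzoate
Conditions: Bu4NF, AcOH, THF, rt
Reagents that add atoms: none
Why: Fluoride desilylation of the primary allylic silyl ether, buffered with acetic acid so that the benzoate neither migrates nor is lost.

Step 11
Reactants: 16 (2R,6R,7aR)-2-[(2E)-4-hydroxybut-2-en-2-yl]-4,4,7a-trimethyl-2,4,5,6,7,7a-hexahydro-1-benzofuran-6-yl benzoate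
Product: 17 (2R,6R,7aR)-2-[(2E)-4-bromobut-2-en-2-yl]-4,4,7a-trimethyl-2,4,5,6,7,7a-hexahydro-1-benzofuran-6-yl benzoate
Conditions: CBr4, PPh3, 2,6-lutidine, CH2Cl2, −20 °C
Reagents that add atoms: carbon tetrabromide, BrC(Br)(Br)Br
Why: Appel bromination converts the primary allylic alcohol into the bromide under neutral, buffered conditions, without allylic transposition or ionisation of the C2–O1 bond.

Step 12
Reactants: 17 (2R,6R,7aR)-2-[(2E)-4-bromobut-2-en-2-yl]-4,4,7a-trimethyl-2,4,5,6,7,7a-hexahydro-1-benzofuran-6-yl benzoate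
Product: 18 {(2E)-3-[(2R,6R,7aR)-6-(benzoyloxy)-4,4,7a-trimethyl-2,4,5,6,7,7a-hexahydro-1-benzofuran-2-yl]but-2-en-1-yl}triphenylphosphonium bromide
Conditions: PPh3, MeCN, rt
Reagents that add atoms: triphenylphosphine, c1ccc(cc1)P(c1ccccc1)c1ccccc1
Why: SN2 quaternisation of triphenylphosphine by the primary allylic bromide gives the C15-type Wittig salt of classical carotenoid assembly.

Step 13
Reactants: 19 ethyl (2E)-4-bromo-2-methylbut-2-enoate
Product: 20 ethyl (2E)-4-(diethoxyphosphoryl)-2-methylbut-2-enoate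
Conditions: P(OEt)3, neat, 110 °C
Reagents that add atoms: triethyl phosphite, CCOP(OCC)OCC
Why: Michaelis–Arbuzov reaction of the primary allylic bromide proceeds with retention of the (E)-enoate geometry.

Step 14
Reactants: 20 ethyl (2E)-4-(diethoxyphosphoryl)-2-methylbut-2-enoate; 21 (2E,4E,6E)-2,7-dimethylocta-2,4,6-trienedial
Product: 23 ethyl (2E,4E,6E,8E,10E)-2,6,11-trimethyl-12-oxododeca-2,4,6,8,10-pentaenoate, via sodium phosphonate carbanion 22 (not isolated)
Conditions: NaN(SiMe3)2, THF, −78 °C; then 21 (3 equiv), −78 to 0 °C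
Reagents that add atoms: none
Why: Horner–Wadsworth–Emmons olefination of one formyl group of the symmetrical dialdehyde, used in excess, is (E)-selective, and the longer conjugated product aldehyde is less electrophilic, which favours mono-olefination.

Step 15
Reactants: 18 {(2E)-3-[(2R,6R,7aR)-6-(benzoyloxy)-4,4,7a-trimethyl-2,4,5,6,7,7a-hexahydro-1-benzofuran-2-yl]but-2-en-1-yl}triphenylphosphonium bromide; 23 ethyl (2E,4E,6E,8E,10E)-2,6,11-trimethyl-12-oxododeca-2,4,6,8,10-pentaenoate
Product: 25 ethyl (2E,4E,6E,8E,10E,12E,14E)-15-[(2R,6R,7aR)-6-(benzoyloxy)-4,4,7a-trimethyl-2,4,5,6,7,7a-hexahydro-1-benzofuran-2-yl]-2,6,11-trimethylhexadeca-2,4,6,8,10,12,14-heptaenoate, via allylic phosphorus ylide 24 (not isolated)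
Conditions: NaN(SiMe3)2, THF, −78 °C; then 23, −78 to 0 °C; then heptane, 80 °C, dark
Reagents that add atoms: none
Why: Wittig olefination of the semi-stabilised allylic ylide with the α-methyl polyenal forms C11=C12, and any (Z) portion of the new disubstituted alkene is equilibrated thermally to the all-(E) polyene as is usual in carotenoid synthesis.

Step 16
Reactants: 25 ethyl (2E,4E,6E,8E,10E,12E,14E)-15-[(2R,6R,7aR)-6-(benzoyloxy)-4,4,7a-trimethyl-2,4,5,6,7,7a-hexahydro-1-benzofuran-2-yl]-2,6,11-trimethylhexadeca-2,4,6,8,10,12,14-heptaenoate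
Product: 26 (2E,4E,6E,8E,10E,12E,14E)-15-[(2R,6R,7aR)-6-hydroxy-4,4,7a-trimethyl-2,4,5,6,7,7a-hexahydro-1-benzofuran-2-yl]-2,6,11-trimethylhexadeca-2,4,6,8,10,12,14-heptaen-1-ol
Conditions: iBu2AlH (5 equiv), CH2Cl2, −78 °C; aq. potassium sodium tartrate
Reagents that add atoms: none
Why: Hydride reduction with iBu2AlH converts the conjugated ester into the allylic alcohol by 1,2-reduction and removes the benzoate in the same operation.

Step 17
Reactants: 26 (2E,4E,6E,8E,10E,12E,14E)-15-[(2R,6R,7aR)-6-hydroxy-4,4,7a-trimethyl-2,4,5,6,7,7a-hexahydro-1-benzofuran-2-yl]-2,6,11-trimethylhexadeca-2,4,6,8,10,12,14-heptaen-1-ol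
Product: 27 (2E,4E,6E,8E,10E,12E,14E)-15-[(2R,6R,7aR)-6-hydroxy-4,4,7a-trimethyl-2,4,5,6,7,7a-hexahydro-1-benzofuran-2-yl]-2,6,11-trimethylhexadeca-2,4,6,8,10,12,14-heptaenal (CNP0118413.1)
Conditions: MnO2, CH2Cl2, rt, dark
Reagents that add atoms: none
Why: Allylic oxidation with MnO2 converts only the polyene-conjugated primary alcohol into the aldehyde and leaves the saturated secondary C6 hydroxyl untouched.

**Compound list**

1 | (tert-butyldimethylsilyloxy)acetaldehyde | O=CCO[Si](C)(C)C(C)(C)C | starting material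
2 | 2-(triphenyl-λ5-phosphanylidene)propanal | CC(C=O)=P(c1ccccc1)(c1ccccc1)c1ccccc1 | starting material
3 | (2E)-4-[(tert-butyldimethylsilyl)oxy]-2-methylbut-2-enal | O=C/C(C)=C/CO[Si](C)(C)C(C)(C)C | intermediate
4 | 3-methoxy-3-methylbut-1-yne | C#CC(C)(C)OC | starting material
5 | methyl(3-methoxy-3-methylbut-1-yn-1-yl)zinc | C[Zn]C#CC(C)(C)OC | intermediate
6 | (2E,4S)-1-[(tert-butyldimethylsilyl)oxy]-7-methoxy-3,7-dimethyloct-2-en-5-yn-4-ol | CC(C)(C)[Si](C)(C)OC/C=C(\C)[C@H](O)C#CC(C)(C)OC | intermediate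
7 | (2E,4R)-1-[(tert-butyldimethylsilyl)oxy]-3,7-dimethylocta-2,5,6-trien-4-ol | CC(C)(C)[Si](C)(C)OC/C=C(\C)[C@H](O)C=C=C(C)C | intermediate
8 | pent-3-yn-2-one | CC#CC(C)=O | starting material
9 | (3E)-4-({(2E,4R)-1-[(tert-butyldimethylsilyl)oxy]-3,7-dimethylocta-2,5,6-trien-4-yl}oxy)pent-3-en-2-one | CC(C)(C)[Si](C)(C)OC/C=C(\C)[C@H](O/C(C)=C/C(C)=O)C=C=C(C)C | intermediate
10 | lithium (3E)-4-({(2E,4R)-1-[(tert-butyldimethylsilyl)oxy]-3,7-dimethylocta-2,5,6-trien-4-yl}oxy)penta-1,3-dien-2-olate | CC(C)(C)[Si](C)(C)OC/C=C(\C)[C@H](O/C(C)=C/C(=C)[O-])C=C=C(C)C.[Li+] | intermediate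
11 | tert-butyl{[(2E,4R)-3,7-dimethyl-4-({(2E)-4-[(triethylsilyl)oxy]penta-2,4-dien-2-yl}oxy)octa-2,5,6-trien-1-yl]oxy}dimethylsilane | CC(C)(C)[Si](C)(C)OC/C=C(\C)[C@H](O/C(C)=C/C(=C)O[Si](CC)(CC)CC)C=C=C(C)C | intermediate
12 | (2R,7aR)-2-[(2E)-4-{[tert-butyl(dimethyl)silyl]oxy}but-2-en-2-yl]-4,4,7a-trimethyl-6-[(triethylsilyl)oxy]-2,4,5,7a-tetrahydro-1-benzofuran | CC(C)(C)[Si](C)(C)OC/C=C(\C)[C@H]1C=C2C(C)(C)CC(O[Si](CC)(CC)CC)=C[C@@]2(C)O1 | intermediate
13 | (2R,7aR)-2-[(2E)-4-{[tert-butyl(dimethyl)silyl]oxy}but-2-en-2-yl]-4,4,7a-trimethyl-2,4,5,7a-tetrahydro-1-benzofuran-6(7H)-one | CC(C)(C)[Si](C)(C)OC/C=C(\C)[C@H]1C=C2C(C)(C)CC(=O)C[C@@]2(C)O1 | intermediate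
14 | (2R,6S,7aR)-2-[(2E)-4-{[tert-butyl(dimethyl)silyl]oxy}but-2-en-2-yl]-4,4,7a-trimethyl-2,4,5,6,7,7a-hexahydro-1-benzofuran-6-ol | CC(C)(C)[Si](C)(C)OC/C=C(\C)[C@H]1C=C2C(C)(C)C[C@H](O)C[C@@]2(C)O1 | intermediate
15 | (2R,6R,7aR)-2-[(2E)-4-{[tert-butyl(dimethyl)silyl]oxy}but-2-en-2-yl]-4,4,7a-trimethyl-2,4,5,6,7,7a-hexahydro-1-benzofuran-6-yl benzoate | CC(C)(C)[Si](C)(C)OC/C=C(\C)[C@H]1C=C2C(C)(C)C[C@@H](OC(=O)c3ccccc3)C[C@@]2(C)O1 | intermediate
16 | (2R,6R,7aR)-2-[(2E)-4-hydroxybut-2-en-2-yl]-4,4,7a-trimethyl-2,4,5,6,7,7a-hexahydro-1-benzofuran-6-yl benzoate | OC/C=C(\C)[C@H]1C=C2C(C)(C)C[C@@H](OC(=O)c3ccccc3)C[C@@]2(C)O1 | intermediate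
17 | (2R,6R,7aR)-2-[(2E)-4-bromobut-2-en-2-yl]-4,4,7a-trimethyl-2,4,5,6,7,7a-hexahydro-1-benzofuran-6-yl benzoate | BrC/C=C(\C)[C@H]1C=C2C(C)(C)C[C@@H](OC(=O)c3ccccc3)C[C@@]2(C)O1 | intermediate
18 | {(2E)-3-[(2R,6R,7aR)-6-(benzoyloxy)-4,4,7a-trimethyl-2,4,5,6,7,7a-hexahydro-1-benzofuran-2-yl]but-2-en-1-yl}triphenylphosphonium bromide | [Br-].c1ccccc1[P+](c1ccccc1)(c1ccccc1)C/C=C(\C)[C@H]1C=C2C(C)(C)C[C@@H](OC(=O)c3ccccc3)C[C@@]2(C)O1 | intermediate
19 | ethyl (2E)-4-bromo-2-methylbut-2-enoate | CCOC(=O)/C(C)=C/CBr | starting material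
20 | ethyl (2E)-4-(diethoxyphosphoryl)-2-methylbut-2-enoate | CCOC(=O)/C(C)=C/CP(=O)(OCC)OCC | intermediate
21 | (2E,4E,6E)-2,7-dimethylocta-2,4,6-trienedial | O=C/C(C)=C/C=C/C=C(\C)C=O | starting material
22 | sodium salt of the C4 carbanion of ethyl (2E)-4-(diethoxyphosphoryl)-2-methylbut-2-enoate | [Na+].CCOC(=O)/C(C)=C/[CH-]P(=O)(OCC)OCC | intermediate
23 | ethyl (2E,4E,6E,8E,10E)-2,6,11-trimethyl-12-oxododeca-2,4,6,8,10-pentaenoate | CCOC(=O)/C(C)=C/C=C/C(C)=C/C=C/C=C(\C)C=O | intermediate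
24 | {(2E)-3-[(2R,6R,7aR)-6-(benzoyloxy)-4,4,7a-trimethyl-2,4,5,6,7,7a-hexahydro-1-benzofuran-2-yl]but-2-en-1-ylidene}triphenyl-λ5-phosphane | c1ccccc1P(c1ccccc1)(c1ccccc1)=C/C=C(\C)[C@H]1C=C2C(C)(C)C[C@@H](OC(=O)c3ccccc3)C[C@@]2(C)O1 | intermediate
25 | ethyl (2E,4E,6E,8E,10E,12E,14E)-15-[(2R,6R,7aR)-6-(benzoyloxy)-4,4,7a-trimethyl-2,4,5,6,7,7a-hexahydro-1-benzofuran-2-yl]-2,6,11-trimethylhexadeca-2,4,6,8,10,12,14-heptaenoate | CCOC(=O)/C(C)=C/C=C/C(C)=C/C=C/C=C(C)/C=C/C=C(\C)[C@H]1C=C2C(C)(C)C[C@@H](OC(=O)c3ccccc3)C[C@@]2(C)O1 | intermediate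
26 | (2E,4E,6E,8E,10E,12E,14E)-15-[(2R,6R,7aR)-6-hydroxy-4,4,7a-trimethyl-2,4,5,6,7,7a-hexahydro-1-benzofuran-2-yl]-2,6,11-trimethylhexadeca-2,4,6,8,10,12,14-heptaen-1-ol | OC/C(C)=C/C=C/C(C)=C/C=C/C=C(C)/C=C/C=C(\C)[C@H]1C=C2C(C)(C)C[C@@H](O)C[C@@]2(C)O1 | intermediate
27 | (2E,4E,6E,8E,10E,12E,14E)-15-[(2R,6R,7aR)-6-hydroxy-4,4,7a-trimethyl-2,4,5,6,7,7a-hexahydro-1-benzofuran-2-yl]-2,6,11-trimethylhexadeca-2,4,6,8,10,12,14-heptaenal | C\C(C=O)=C/C=C/C(C)=C/C=C/C=C(C)/C=C/C=C(\C)[C@H]1C=C2C(C)(C)C[C@@H](O)C[C@@]2(C)O1 | target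

**Step count and risks**

Total step count: 17. Longest linear sequence: 15 (steps 1–12, 15–17).

Steps most likely to fail:

1. Step 6. The [3,3] shift of the doubly allylic enol ether may outrun the cycloaddition, facial discrimination at C7a by the remote C2 centre may be poor, and a 1,5-hydrogen shift may drain the cisoid diene.

2. Step 4. Conjugate addition of the hindered secondary alkoxide to the β-methyl ynone may be too slow, so that phosphine-induced oligomerisation of the ynone or base-induced cyclisation of the allenol takes over. The fallback sets out from 7 and comes back at 9. Pentane-2,4-dione is converted with (COCl)2 and catalytic DMF into (3E)-4-chloropent-3-en-2-one F1. The sodium alkoxide of 7 (NaH, THF, 0 °C) then displaces chloride by addition–elimination at the vinylogous acyl carbon to give 9.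

3. Step 9. Activation of the crowded axial hydroxyl may fail, or anti-elimination to the cyclohexene may compete with substitution. The fallback sets out from 13 and comes back at 15. Electron-transfer reduction of 13 under thermodynamic control (SmI2, H2O, Et3N, THF, rt), in which the ketyl-derived carbanion is protonated to the more stable equatorial carbinol, should give (2R,6R,7aR)-2-[(2E)-4-{[tert-butyl(dimethyl)silyl]oxy}but-2-en-2-yl]-4,4,7a-trimethyl-2,4,5,6,7,7a-hexahydro-1-benzofuran-6-ol F2. Benzoylation (PhCOCl, pyridine) then gives 15.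

**Further compounds**

F1 | step 4 | (3E)-4-chloropent-3-en-2-one | CC(=O)/C=C(\C)Cl
F2 | step 9 | (2R,6R,7aR)-2-[(2E)-4-{[tert-butyl(dimethyl)silyl]oxy}but-2-en-2-yl]-4,4,7a-trimethyl-2,4,5,6,7,7a-hexahydro-1-benzofuran-6-ol | CC(C)(C)[Si](C)(C)OC/C=C(\C)[C@H]1C=C2C(C)(C)C[C@@H](O)C[C@@]2(C)O1
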